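## The problem

CNP0163979.2 is a C37 nor-carotenoid. A 3-hydroxy-2,6,6-trimethylcyclohexene (ring A, C1–C6) is tied through the C7≡C8 alkyne to an all-E tetraene with methyl branches at C9 and C16. The chain ends at C17 as the (Z)-ylidene group on Cγ of a butenolide (ring C), and Cα of ring C carries an (E)-C8′=C7′ vinyl link to a 3′,5′,6′-trihydroxy-1′,1′,5′-trimethylcyclohexane (ring B). There are four stereocentres. C3 of ring A (R) is isolated and nothing in the molecule can direct it. In ring B the secondary carbinol C3′ can control both tertiary carbinols: an epoxide placed syn to the C3′ hydroxyl and opened at C5′ with inversion gives exactly the required C3′/C6′-cis, C5′-trans triol. The two rings cannot influence each other, so each needs its own absolute control. The polyene–ylidene-lactone chromophore is sensitive to light, acid, strong base and long contact with palladium. The two methyl-bearing enyne double bonds (C9=C10, and C15=C16 before ring C is closed) have little thermodynamic preference for E, so they must be made stereospecifically and never equilibrated, and the tertiary C6′ carbinol does not tolerate strong acid. The feature that opens the problem is that ring A and the carbon skeleton of ring B are the same unit, a 2,6,6-trimethylcyclohexene with oxygen on C3, methyl on C5 and the side-chain carbon C7 on C6, differing only in the sense of C3. One achiral C3 ketone of this skeleton, made by closing C4–C5 and C1–C6 in a [4+2] cycloaddition, can therefore serve both rings.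

## Retrosynthesis

**Cα–C8′ (ring C to the vinyl link).** Target 29 is cut into bromobutenolide 25 and the ring B (E)-vinylstannane 28. Cutting C6′–C7′ instead would need a vinyl-metal addition to a hindered α-hydroxy ketone with facial control. Cutting C7′=C8′ by olefination would put a carbanion next to the lactone. The sp2–sp2 cut gives two halves with one carbocycle each, all hydroxyls free. The forward Stille coupling must run near room temperature and keep both alkene geometries.

**Ring C (Cβ–Cγ and O–Cγ).** 25 is opened to the terminal alkyne 21 and (E)-2,3-dibromoacrylic acid 23, which comes from propiolic acid 22 and bromine; the open enynoic acid 24 is passed through without isolation. Against an aldol/elimination on a preformed butenolide, this cut fixes the (Z)-ylidene geometry by the anti course of the lactonisation and brings the lactone carbonyl in without CO. The forward reaction must choose the C–Br bond β to the carboxyl and close 5-exo, not 6-endo.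

**C13=C14.** 21 is cut to the dienynal 14 and the silylated enynyl phosphonate 19; the C-silyl tetraenediyne 20 is desilylated in the same flask. The carbanion is placed on the small C6 piece and the ring A side is kept as an aldehyde, because a carbanion on the ring A side would be conjugated to the C9=C10 enyne and could scramble it. 19 is three routine steps from commercial (E)-3-methylpent-2-en-4-yn-1-ol 15, through 16, 17 and 18. The olefination must be E-selective and cold enough to keep C15=C16.

**C11=C12 and C8–C9.** 14 comes from the C15 enynal 13 by a two-carbon Wittig homologation. 13 comes from the diol 12 and 12 from the enynoate 11. 11 is cut at C8–C9 into the ring A alkyne 9 and ethyl but-2-ynoate 3. This cut is preferred to a Sonogashira coupling with an (E)-3-iodobutenyl unit because the palladium-catalysed syn addition of the alkyne C–H across the ynoate sets C9=C10 as E by mechanism, needs no vinyl iodide synthesis, and reuses a starting material already in the plan.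

**Ring B side chain and triad.** 28 comes from the ethynyl triol 27 by hydrostannation. 27 comes from the (S)-enynol 10 through the syn-epoxide 26. The C3′ hydroxyl directs the epoxide, and water opens it at the non-propargylic, less hindered C5′ with inversion. Dihydroxylation would give the wrong (cis) diol, and an anti-epoxide would invite attack of the C3′ hydroxyl on C6′.

**C3 and C3′.** 9 (R) and 10 (S) both come from the achiral ketone 4-ethynyl-3,5,5-trimethylcyclohex-3-en-1-one 8 by two ketoreductases of opposite selectivity. This is the point where the one ring synthesis divides, and no material is discarded.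

**Ester to alkyne before the ketone is unmasked.** 8 is traced through the silyl enol ether enyne 7, the aldehyde 6 and the alcohol 5 to the Diels–Alder adduct 4. Carrying the ketone as its tert-butyldimethylsilyl enol ether through the homologation means C7/C8 are installed once, not once per enantiomer. It also means the β,γ-unsaturated ketone is exposed only in the step before its reduction, and then as the less acidic enyne ketone rather than a vinylogous β-keto ester.

**The ring (C4–C5 and C1–C6).** 4 is cut into 2-(tert-butyldimethylsilyloxy)-4-methylpenta-1,3-diene 2 and ethyl but-2-ynoate 3; 2 is the kinetic silyl dienol ether of mesityl oxide 1. Both ring bonds, the gem-dimethyl group, the C5 methyl, the C3 oxygen and the C7 carbon arrive in one step from two five- to six-carbon commodity compounds. The forward reaction must give the "para" regiochemistry and overcome the hindered gem-dimethyl terminus.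

## Roads not taken

**Alternative 1:** The cut is at the two tertiary C–O bonds of ring B (C5′–O and C6′–O). In the forward key step VO(acac)2 and tert-butyl hydroperoxide would epoxidise the enynol A2 on the face of its hydroxyl to the syn-epoxide A3, and aqueous acid would open A3 at C5′ with inversion to the ethynyl triol A1.
- Merits: one stereocentre sets two more, no protecting group is needed, it runs in one flask, and the ethynyl group is the handle for the vinyl link.
- Weak points: the delivery needs the hydroxyl axial and syn to an axial methyl, the alkene is deactivated by the alkyne, and the opening must avoid the propargylic C6′. Above all, the plan presupposes enantiopure A2 and says nothing about where the ring carbons, the C3′ configuration or ring A come from.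
- Comparison: this road feeds into the chosen plan rather than competing with it. A2, A3 and A1 are compounds 10, 26 and 27, and step 19 is this operation. For C5′ and C6′ it is as good as anything available, which is why it is taken over. What the chosen plan adds is the supply of A2 and of its enantiomer from one achiral ketone.

**Alternative 2:** The cut is at the lactone carbonyl (C(=O)–Cα and C(=O)–O). In the forward key step PdCl2(PPh3)2, CO and Et3N would convert the (Z)-β-iodoenone A5 into an acylpalladium at Cα, which the enol oxygen of the ketone traps to close ring C in the silyl-protected butenolide A4.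
- Merits: the carbonyl carbon comes from CO, ring C is formed on a short robust chain, and the tetraene never sees the ring C-forming palladium step. It is also more atom-economic than the chosen dibromo acid 23, one bromine of which ends as tin bromide.
- Weak points: A5 is a cross-conjugated iododienone that must be made regio- and stereodefined with ring B already attached. Its β,γ-unsaturated CH2 can enolise so as to move the C15=C16 bond. Two silyl ethers must be put on and removed. After A4, ring A and five chain carbons are still missing and would have to be added by olefination beside a base-sensitive ylidene lactone.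
- Comparison: in the chosen plan ring C closes in the same flask as a C–C bond on a complete ring A half, no olefination follows the lactone, and no protecting group is used. Alternative 2 does not address the carbocycles at all.

**Alternative 3:** The cut is at C3′–O and C6′–O. In the forward key step singlet oxygen would add [4+2] across C3′ and C6′ of the ethynyl diene A7, itself from safranal A8, to give the endoperoxide A6. O–O reduction and hydration of C4′=C5′ would follow.
- Merits: two C–O bonds, cis by necessity, are made in one step from a cheap terpenoid aldehyde. The C3′/C6′ relationship that the chosen plan builds over three steps from its ketone comes at once, and in that respect this road is shorter.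
- Weak points: A6 is racemic because A7 is achiral, so a resolution loses half the material. The hydration must place the C5′ hydroxyl anti to the C6′ oxygen with nothing to direct that face. The O–O bond must be reduced beside an alkyne. Ring A, which has no C6 oxygen, needs a second ring synthesis.
- Comparison: against the shorter access to the C3′/C6′ pair, the chosen plan sets absolute configuration by reduction with both enantiomers used, a C5′ centre set by a stereospecific anti opening, and one ring synthesis for both rings.

Key step: step 2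

Remark on the chemistry: the two ketoreductases are named by the enantiomer they deliver; which enzymes of a commercial panel do so is settled by screening. Locants C1–C17, Cα–Cγ and C1′–C8′ are those defined in the first section; compound names use systematic locants.

## Route

Step 1
Reactants: 1 mesityl oxide (4-methylpent-3-en-2-one)
Product: 2 2-(tert-butyldimethylsilyloxy)-4-methylpenta-1,3-diene
Conditions: LDA, THF, −78 °C; then TBSCl, DMPU, −78 °C → rt
Reagents that add atoms: tert-butyldimethylsilyl chloride, CC(C)(C)[Si](C)(C)Cl
Why: Kinetic deprotonation of the enone at the α′-methyl group and O-silylation of the lithium enolate give the cross-conjugated 2-silyloxydiene (kinetic enolate trapping). The tert-butyldimethylsilyl group is chosen over trimethylsilyl so that the enol ether survives the heat of step 2 and steps 3–5.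

Step 2
Reactants: 2 2-(tert-butyldimethylsilyloxy)-4-methylpenta-1,3-diene; 3 ethyl but-2-ynoate
Product: 4 ethyl 4-[(tert-butyldimethylsilyl)oxy]-2,6,6-trimethylcyclohexa-1,4-diene-1-carboxylate
Conditions: neat, 2 (1.5 equiv), BHT (cat.), sealed tube, 150 °C
Reagents that add atoms: none
Why: A concerted, asynchronous, thermally allowed [4+2] cycloaddition of normal electron demand joins the diene termini to the two alkyne carbons and forms the C4–C5 and C1–C6 bonds in one step. The closest known reaction type is the thermal Diels–Alder reaction of 2-silyloxybuta-1,3-dienes with alkynoates to give 1-silyloxycyclohexa-1,4-dienes. The six-membered carbocycle is closed intermolecularly, suprafacially on both components, and the quaternary carbon prevents aromatisation of the 1,4-diene. No stereocentre is formed; the adduct is achiral. The selectivity needed is regiochemical, with the silyloxy carbon opposite the ester-bearing carbon. It is secured by the large HOMO coefficient at the CH2 terminus of the 2-donor diene matching the large LUMO coefficient at the β-carbon of the ynoate, so that bond leads and the congested bond from the CMe2 terminus to the α-carbon lags. The Z-methyl of the gem-dimethyl terminus disfavours the s-cis conformer, hence the forcing neat conditions with a radical inhibitor; the 2-silyloxy group helps by also destabilising the s-trans conformer.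

Step 3
Reactants: 4 ethyl 4-[(tert-butyldimethylsilyl)oxy]-2,6,6-trimethylcyclohexa-1,4-diene-1-carboxylate
Product: 5 {4-[(tert-butyldimethylsilyl)oxy]-2,6,6-trimethylcyclohexa-1,4-dien-1-yl}methanol
Conditions: DIBAL-H, CH2Cl2, −78 → 0 °C; aq. Rochelle salt
Reagents that add atoms: none
Why: Hydride reduction of the hindered conjugated ester to the allylic alcohol, as for cyclogeranate esters. The silyl enol ether is inert to the hydride and to the neutral tartrate work-up.

Step 4
Reactants: 5 {4-[(tert-butyldimethylsilyl)oxy]-2,6,6-trimethylcyclohexa-1,4-dien-1-yl}methanol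
Product: 6 4-[(tert-butyldimethylsilyl)oxy]-2,6,6-trimethylcyclohexa-1,4-diene-1-carbaldehyde
Conditions: MnO2, CH2Cl2, rt
Reagents that add atoms: none
Why: Selective allylic oxidation on the MnO2 surface under neutral conditions, which leaves the silyl enol ether and the bis-allylic CH2 untouched.

Step 5
Reactants: 6 4-[(tert-butyldimethylsilyl)oxy]-2,6,6-trimethylcyclohexa-1,4-diene-1-carbaldehyde
Product: 7 tert-butyl[(4-ethynyl-3,3,5-trimethylcyclohexa-1,4-dien-1-yl)oxy]dimethylsilane
Conditions: TMSCHN2, LDA, THF, −78 °C → rt
Reagents that add atoms: (trimethylsilyl)diazomethane, C[Si](C)(C)C=[N+]=[N-]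
Why: Colvin rearrangement: the lithiated diazo compound adds to the aldehyde, Peterson-type loss of silanolate gives a diazoalkene, and N2 loss followed by a 1,2-hydrogen shift of the alkylidene carbene gives the terminal alkyne. It is preferred to dibromo-olefination (acid traces would cleave the enol ether) and to methanolic Ohira–Bestmann conditions (conjugate addition to the enal).

Step 6
Reactants: 7 tert-butyl[(4-ethynyl-3,3,5-trimethylcyclohexa-1,4-dien-1-yl)oxy]dimethylsilane
Product: 8 4-ethynyl-3,5,5-trimethylcyclohex-3-en-1-one
Conditions: TBAF, AcOH, THF, 0 °C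
Reagents that add atoms: none
Why: Fluoride cleaves the Si–O bond and acetic acid protonates the enolate on the carbon next to the gem-dimethyl group, so the ketone appears without involving the enyne. The buffered, cold conditions avoid migration of the ring alkene into conjugation with the ketone.

Step 7
Reactants: 8 4-ethynyl-3,5,5-trimethylcyclohex-3-en-1-one
Product: 9 (1R)-4-ethynyl-3,5,5-trimethylcyclohex-3-en-1-ol
Conditions: ketoreductase delivering the (R)-alcohol, NADP+ (cat.), i-PrOH, phosphate buffer pH 7, DMSO (5%), 30 °C
Reagents that add atoms: none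
Why: Enzymatic ketone reduction with cofactor recycling by propan-2-ol; the enzyme delivers hydride to one carbonyl face and so sets C3 as R. The two flanks of the ketone (flat CH2–C(Me)=C against CH2–CMe2) should differ enough for an active site to distinguish, and neutral buffer should not isomerise the β,γ-enone.

Step 8
Reactants: 8 4-ethynyl-3,5,5-trimethylcyclohex-3-en-1-one
Product: 10 (1S)-4-ethynyl-3,5,5-trimethylcyclohex-3-en-1-ol
Conditions: ketoreductase delivering the (S)-alcohol, NADP+ (cat.), i-PrOH, phosphate buffer pH 7, DMSO (5%), 30 °C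
Reagents that add atoms: none
Why: The same enzymatic reduction with an enzyme of opposite facial preference sets C3′ for ring B; the enzyme alone controls the new stereocentre.

Step 9
Reactants: 9 (1R)-4-ethynyl-3,5,5-trimethylcyclohex-3-en-1-ol; 3 ethyl but-2-ynoate
Product: 11 ethyl (2E)-5-[(4R)-4-hydroxy-2,6,6-trimethylcyclohex-1-en-1-yl]-3-methylpent-2-en-4-ynoate
Conditions: Pd(OAc)2 (cat.), tris(2,6-dimethoxyphenyl)phosphine (cat.), THF, rt
Reagents that add atoms: none
Why: Palladium-catalysed cross-addition of a terminal (donor) alkyne to an alkynoate (acceptor): the alkynylpalladium adds syn with the alkynyl group at the β-carbon and protonolysis follows with retention. The alkynyl group therefore ends trans to the ester, which is the E geometry at C9=C10, and no base or halide is involved, so the free hydroxyl is tolerated.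

Step 10
Reactants: 11 ethyl (2E)-5-[(4R)-4-hydroxy-2,6,6-trimethylcyclohex-1-en-1-yl]-3-methylpent-2-en-4-ynoate
Product: 12 (1R)-4-[(3E)-5-hydroxy-3-methylpent-3-en-1-yn-1-yl]-3,5,5-trimethylcyclohex-3-en-1-ol
Conditions: DIBAL-H (3 equiv), CH2Cl2, −78 °C; aq. Rochelle salt
Reagents that add atoms: none
Why: 1,2-Reduction of the conjugated ester to the allylic alcohol; the ring alkoxide is a spectator and the enyne geometry is untouched.

Step 11
Reactants: 12 (1R)-4-[(3E)-5-hydroxy-3-methylpent-3-en-1-yn-1-yl]-3,5,5-trimethylcyclohex-3-en-1-ol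
Product: 13 (2E)-5-[(4R)-4-hydroxy-2,6,6-trimethylcyclohex-1-en-1-yl]-3-methylpent-2-en-4-ynal
Conditions: MnO2, CH2Cl2, rt
Reagents that add atoms: none
Why: MnO2 oxidises only the primary allylic alcohol; the saturated secondary ring hydroxyl is not touched.

Step 12
Reactants: 13 (2E)-5-[(4R)-4-hydroxy-2,6,6-trimethylcyclohex-1-en-1-yl]-3-methylpent-2-en-4-ynal
Product: 14 (2E,4E)-7-[(4R)-4-hydroxy-2,6,6-trimethylcyclohex-1-en-1-yl]-5-methylhepta-2,4-dien-6-ynal
Conditions: Ph3P=CHCHO (1.2 equiv), toluene, 80 °C
Reagents that add atoms: (triphenylphosphoranylidene)acetaldehyde, O=CC=P(c1ccccc1)(c1ccccc1)c1ccccc1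
Why: Wittig reaction with the formyl-stabilised ylide, an E-selective two-carbon homologation of an enal to a dienal, sets C11=C12. The ylide is kept near stoichiometric so that the less electrophilic dienal is not homologated again.

Step 13
Reactants: 15 (2E)-3-methylpent-2-en-4-yn-1-ol
Product: 17 (2E)-3-methyl-5-(trimethylsilyl)pent-2-en-4-yn-1-ol, via O,C-bis(trimethylsilyl) enynol 16 (not isolated)
Conditions: EtMgBr (2.2 equiv), THF, 0 → 40 °C; TMSCl (2.2 equiv); then 1 M aq. H2SO4, rt
Reagents that add atoms: chlorotrimethylsilane, C[Si](C)(C)Cl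
Why: Double deprotonation (O–H and alkyne C–H) and bis-silylation, then acid cleavage of the labile O–Si bond, leaves the C-silyl alkyne. This masks the acidic alkyne proton for the carbanion chemistry of step 16.

Step 14
Reactants: 17 (2E)-3-methyl-5-(trimethylsilyl)pent-2-en-4-yn-1-ol
Product: 18 [(3E)-5-bromo-3-methylpent-3-en-1-yn-1-yl]trimethylsilane
Conditions: CBr4, PPh3, CH2Cl2, 0 °C
Reagents that add atoms: carbon tetrabromide, BrC(Br)(Br)Br
Why: Appel bromination by SN2 displacement at the primary allylic carbon under neutral conditions, which keeps the alkene geometry and the C–Si bond.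

Step 15
Reactants: 18 [(3E)-5-bromo-3-methylpent-3-en-1-yn-1-yl]trimethylsilane
Product: 19 diethyl [(2E)-3-methyl-5-(trimethylsilyl)pent-2-en-4-yn-1-yl]phosphonate
Conditions: P(OEt)3, neat, 100 °C
Reagents that add atoms: triethyl phosphite, CCOP(OCC)OCC
Why: Michaelis–Arbuzov reaction: SN2 attack of the phosphite on the allylic bromide, then dealkylation of the phosphonium ion by bromide.

Step 16
Reactants: 14 (2E,4E)-7-[(4R)-4-hydroxy-2,6,6-trimethylcyclohex-1-en-1-yl]-5-methylhepta-2,4-dien-6-ynal; 19 diethyl [(2E)-3-methyl-5-(trimethylsilyl)pent-2-en-4-yn-1-yl]phosphonate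
Product: 21 (1R)-4-[(3E,5E,7E,9E)-3,10-dimethyldodeca-3,5,7,9-tetraene-1,11-diyn-1-yl]-3,5,5-trimethylcyclohex-3-en-1-ol, via C-silyl tetraenediyne 20 (not isolated)
Conditions: 19 (2.2 equiv), NaHMDS, THF, −78 °C; then 14, −78 → 0 °C; then K2CO3, MeOH, rt
Reagents that add atoms: none
Why: Horner–Wadsworth–Emmons olefination: the allylic phosphonate carbanion adds reversibly to the aldehyde and syn-elimination from the oxaphosphetane gives the E-configured C13=C14 bond. The low temperature is meant to keep the C15=C16 geometry of the carbanion, the excess anion absorbs the free hydroxyl, and carbonate in methanol then removes the alkynyl silyl group in the same flask.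

Step 17
Reactants: 22 propiolic acid
Product: 23 (2E)-2,3-dibromoprop-2-enoic acid
Conditions: Br2, CHCl3, 0 °C → rt, dark
Reagents that add atoms: bromine, BrBr
Why: Electrophilic anti addition of bromine across the triple bond gives the E-dibromide, in which the β-bromine is cis to the carboxyl group as the later lactonisation requires.

Step 18
Reactants: 21 (1R)-4-[(3E,5E,7E,9E)-3,10-dimethyldodeca-3,5,7,9-tetraene-1,11-diyn-1-yl]-3,5,5-trimethylcyclohex-3-en-1-ol; 23 (2E)-2,3-dibromoprop-2-enoic acid
Product: 25 (5Z)-3-bromo-5-{(2E,4E,6E,8E)-11-[(4R)-4-hydroxy-2,6,6-trimethylcyclohex-1-en-1-yl]-2,9-dimethylundeca-2,4,6,8-tetraen-10-yn-1-ylidene}furan-2(5H)-one, via bromoenynoic acid 24 (not isolated)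
Conditions: Pd(PPh3)4 (cat.), CuI (cat.), Et3N, MeCN, rt, dark, degassed
Reagents that add atoms: none
Why: Sonogashira coupling with lactonisation in the same flask: zerovalent palladium inserts into the more electron-poor C–Br bond β to the carboxyl, and coupling with the copper acetylide proceeds with retention. The cis carboxylate then adds anti across the metal-activated alkyne in a 5-exo-dig closure and protodemetalation gives the Z-ylidene lactone; the α-bromine should survive at room temperature for step 21.

Step 19
Reactants: 10 (1S)-4-ethynyl-3,5,5-trimethylcyclohex-3-en-1-ol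
Product: 27 (1R,2S,4R)-1-ethynyl-2,6,6-trimethylcyclohexane-1,2,4-triol, via syn-epoxy alcohol 26 (not isolated)
Conditions: VO(acac)2 (cat.), t-BuOOH, CH2Cl2, 0 °C → rt; then 1 M aq. HClO4, THF, 0 °C
Reagents that add atoms: tert-butyl hydroperoxide, CC(C)(C)OO; water, O
Why: Hydroxyl-directed epoxidation: the vanadate ester of the homoallylic C3′ hydroxyl delivers the peroxide oxygen to its own face, which sets C6′–O syn. Acid-catalysed trans-diaxial hydrolysis (Fürst–Plattner) at the tertiary, non-propargylic and less hindered C5′ then occurs with inversion, which sets C5′–OH anti. The syn hydroxyl cannot reach the back side of either epoxide carbon, so no bridged ether should form.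

Step 20
Reactants: 27 (1R,2S,4R)-1-ethynyl-2,6,6-trimethylcyclohexane-1,2,4-triol
Product: 28 (1S,2S,4R)-2,6,6-trimethyl-1-[(E)-2-(tributylstannyl)ethenyl]cyclohexane-1,2,4-triol
Conditions: Bu3SnH, PdCl2(PPh3)2 (cat.), THF, 0 °C
Reagents that add atoms: tributyltin hydride, CCCC[SnH](CCCC)CCCC
Why: Palladium-catalysed syn hydrostannation of a terminal alkyne; the bulky tertiary carbinol centre sends tin to the terminal carbon, giving the (E)-β-stannyl alkene. Free hydroxyls are tolerated.

Step 21
Reactants: 25 (5Z)-3-bromo-5-{(2E,4E,6E,8E)-11-[(4R)-4-hydroxy-2,6,6-trimethylcyclohex-1-en-1-yl]-2,9-dimethylundeca-2,4,6,8-tetraen-10-yn-1-ylidene}furan-2(5H)-one; 28 (1S,2S,4R)-2,6,6-trimethyl-1-[(E)-2-(tributylstannyl)ethenyl]cyclohexane-1,2,4-triol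
Product: 29 CNP0163979.2, (5Z)-5-{(2E,4E,6E,8E)-11-[(4R)-4-hydroxy-2,6,6-trimethylcyclohex-1-en-1-yl]-2,9-dimethylundeca-2,4,6,8-tetraen-10-yn-1-ylidene}-3-{(E)-2-[(1S,2S,4R)-1,2,4-trihydroxy-2,6,6-trimethylcyclohexyl]ethenyl}furan-2(5H)-one
Conditions: Pd2(dba)3 (cat.), AsPh3, DMF, rt → 40 °C, dark
Reagents that add atoms: none
Why: Stille coupling: zerovalent palladium inserts into the α-C–Br bond of the butenolide, the arsine ligand speeds transmetalation from the vinylstannane, and reductive elimination keeps both alkene geometries. The neutral conditions suit the lactone, the polyene and four free hydroxyls.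

## Compound list

1 | mesityl oxide (4-methylpent-3-en-2-one) | CC(C)=CC(C)=O | starting material
2 | 2-(tert-butyldimethylsilyloxy)-4-methylpenta-1,3-diene | CC(C)=CC(=C)O[Si](C)(C)C(C)(C)C | intermediate
3 | ethyl but-2-ynoate | CC#CC(=O)OCC | starting material
4 | ethyl 4-[(tert-butyldimethylsilyl)oxy]-2,6,6-trimethylcyclohexa-1,4-diene-1-carboxylate | CCOC(=O)C1=C(C)CC(O[Si](C)(C)C(C)(C)C)=CC1(C)C | intermediate
5 | {4-[(tert-butyldimethylsilyl)oxy]-2,6,6-trimethylcyclohexa-1,4-dien-1-yl}methanol | CC1=C(CO)C(C)(C)C=C(O[Si](C)(C)C(C)(C)C)C1 | intermediate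
6 | 4-[(tert-butyldimethylsilyl)oxy]-2,6,6-trimethylcyclohexa-1,4-diene-1-carbaldehyde | CC1=C(C=O)C(C)(C)C=C(O[Si](C)(C)C(C)(C)C)C1 | intermediate
7 | tert-butyl[(4-ethynyl-3,3,5-trimethylcyclohexa-1,4-dien-1-yl)oxy]dimethylsilane | CC1=C(C#C)C(C)(C)C=C(O[Si](C)(C)C(C)(C)C)C1 | intermediate
8 | 4-ethynyl-3,5,5-trimethylcyclohex-3-en-1-one | CC1=C(C#C)C(C)(C)CC(=O)C1 | intermediate
9 | (1R)-4-ethynyl-3,5,5-trimethylcyclohex-3-en-1-ol | CC1=C(C#C)C(C)(C)C[C@H](O)C1 | intermediate
10 | (1S)-4-ethynyl-3,5,5-trimethylcyclohex-3-en-1-ol | CC1=C(C#C)C(C)(C)C[C@@H](O)C1 | intermediate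
11 | ethyl (2E)-5-[(4R)-4-hydroxy-2,6,6-trimethylcyclohex-1-en-1-yl]-3-methylpent-2-en-4-ynoate | CC1=C(C#C/C(C)=C/C(=O)OCC)C(C)(C)C[C@H](O)C1 | intermediate
12 | (1R)-4-[(3E)-5-hydroxy-3-methylpent-3-en-1-yn-1-yl]-3,5,5-trimethylcyclohex-3-en-1-ol | CC1=C(C#C/C(C)=C/CO)C(C)(C)C[C@H](O)C1 | intermediate
13 | (2E)-5-[(4R)-4-hydroxy-2,6,6-trimethylcyclohex-1-en-1-yl]-3-methylpent-2-en-4-ynal | CC1=C(C#C/C(C)=C/C=O)C(C)(C)C[C@H](O)C1 | intermediate
14 | (2E,4E)-7-[(4R)-4-hydroxy-2,6,6-trimethylcyclohex-1-en-1-yl]-5-methylhepta-2,4-dien-6-ynal | CC1=C(C#C/C(C)=C/C=C/C=O)C(C)(C)C[C@H](O)C1 | intermediate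
15 | (2E)-3-methylpent-2-en-4-yn-1-ol | C#C/C(C)=C/CO | starting material
16 | trimethyl{[(2E)-3-methyl-5-(trimethylsilyl)pent-2-en-4-yn-1-yl]oxy}silane | C[Si](C)(C)C#C/C(C)=C/CO[Si](C)(C)C | intermediate
17 | (2E)-3-methyl-5-(trimethylsilyl)pent-2-en-4-yn-1-ol | C[Si](C)(C)C#C/C(C)=C/CO | intermediate
18 | [(3E)-5-bromo-3-methylpent-3-en-1-yn-1-yl]trimethylsilane | C[Si](C)(C)C#C/C(C)=C/CBr | intermediate
19 | diethyl [(2E)-3-methyl-5-(trimethylsilyl)pent-2-en-4-yn-1-yl]phosphonate | CCOP(=O)(OCC)C/C=C(C)/C#C[Si](C)(C)C | intermediate
20 | (1R)-4-[(3E,5E,7E,9E)-3,10-dimethyl-12-(trimethylsilyl)dodeca-3,5,7,9-tetraene-1,11-diyn-1-yl]-3,5,5-trimethylcyclohex-3-en-1-ol | CC1=C(C#C/C(C)=C/C=C/C=C/C=C(C)/C#C[Si](C)(C)C)C(C)(C)C[C@H](O)C1 | intermediate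
21 | (1R)-4-[(3E,5E,7E,9E)-3,10-dimethyldodeca-3,5,7,9-tetraene-1,11-diyn-1-yl]-3,5,5-trimethylcyclohex-3-en-1-ol | CC1=C(C#C/C(C)=C/C=C/C=C/C=C(C)/C#C)C(C)(C)C[C@H](O)C1 | intermediate
22 | propiolic acid | C#CC(=O)O | starting material
23 | (2E)-2,3-dibromoprop-2-enoic acid | OC(=O)/C(Br)=C\Br | intermediate
24 | (2E,6E,8E,10E,12E)-2-bromo-15-[(4R)-4-hydroxy-2,6,6-trimethylcyclohex-1-en-1-yl]-6,13-dimethylpentadeca-2,6,8,10,12-pentaene-4,14-diynoic acid | CC1=C(C#C/C(C)=C/C=C/C=C/C=C(C)/C#C/C=C(/Br)C(=O)O)C(C)(C)C[C@H](O)C1 | intermediate
25 | (5Z)-3-bromo-5-{(2E,4E,6E,8E)-11-[(4R)-4-hydroxy-2,6,6-trimethylcyclohex-1-en-1-yl]-2,9-dimethylundeca-2,4,6,8-tetraen-10-yn-1-ylidene}furan-2(5H)-one | CC1=C(C#C/C(C)=C/C=C/C=C/C=C(C)/C=C2C=C(Br)C(=O)O/2)C(C)(C)C[C@H](O)C1 | intermediate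
26 | (1R,3R,6R)-6-ethynyl-1,5,5-trimethyl-7-oxabicyclo[4.1.0]heptan-3-ol (epoxide cis to the hydroxyl) | C#C[C@]1(O2)C(C)(C)C[C@@H](O)C[C@]12C | intermediate
27 | (1R,2S,4R)-1-ethynyl-2,6,6-trimethylcyclohexane-1,2,4-triol | C#C[C@]1(O)C(C)(C)C[C@@H](O)C[C@]1(C)O | intermediate
28 | (1S,2S,4R)-2,6,6-trimethyl-1-[(E)-2-(tributylstannyl)ethenyl]cyclohexane-1,2,4-triol | CCCC[Sn](CCCC)(CCCC)/C=C/[C@]1(O)C(C)(C)C[C@@H](O)C[C@]1(C)O | intermediate
29 | CNP0163979.2, (5Z)-5-{(2E,4E,6E,8E)-11-[(4R)-4-hydroxy-2,6,6-trimethylcyclohex-1-en-1-yl]-2,9-dimethylundeca-2,4,6,8-tetraen-10-yn-1-ylidene}-3-{(E)-2-[(1S,2S,4R)-1,2,4-trihydroxy-2,6,6-trimethylcyclohexyl]ethenyl}furan-2(5H)-one | CC1=C(C#C/C(C)=C/C=C/C=C/C=C(C)/C=C2C=C(/C=C/[C@]3(O)C(C)(C)C[C@@H](O)C[C@]3(C)O)C(=O)O/2)C(C)(C)C[C@H](O)C1 | target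

## Step count and risks

Total step count: 21. Longest linear sequence: 14 steps (steps 1–7, 9–12, 16, 18, 21).

**Step 2 (key step).** The most likely failure is low conversion. The Z-methyl of the diene disfavours the reactive s-cis conformer and the second bond forms at a neopentyl-like carbon. At the temperature then needed, a 1,5-hydrogen shift of the diene to its linear isomer (which would give a regioisomeric adduct), loss of the silyl group or polymerisation of the ynoate may take over.
Fallback: set out from mesityl oxide 1 and condense it with ethyl acetoacetate under BF3·OEt2 (Michael addition, then aldol condensation) to ethyl 2,6,6-trimethyl-4-oxocyclohex-2-ene-1-carboxylate F1. Soft enolisation with TBSOTf and Et3N gives the ester-conjugated dienol ether ethyl 4-[(tert-butyldimethylsilyl)oxy]-2,6,6-trimethylcyclohexa-1,3-diene-1-carboxylate F2. DIBAL-H gives {4-[(tert-butyldimethylsilyl)oxy]-2,6,6-trimethylcyclohexa-1,3-dien-1-yl}methanol F3, MnO2 gives 4-[(tert-butyldimethylsilyl)oxy]-2,6,6-trimethylcyclohexa-1,3-diene-1-carbaldehyde F4, and the Colvin rearrangement gives tert-butyl[(4-ethynyl-3,5,5-trimethylcyclohexa-1,3-dien-1-yl)oxy]dimethylsilane F5. Buffered fluoride, with kinetic α-protonation of the dienolate, returns to the route at ketone 8.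

**Steps 7 and 8.** The enzymes may discriminate the carbonyl faces poorly, because the two flanks differ only at the β-positions. During a long incubation the ring alkene of 8 may also drift into conjugation with the ketone.
Fallback: set out from 8 and reduce it with NaBH4 to rac-4-ethynyl-3,5,5-trimethylcyclohex-3-en-1-ol F6. Resolve F6 by lipase-catalysed acylation (Burkholderia cepacia lipase, vinyl acetate). Drawn for the case that the (R)-alcohol is acylated, this gives (1R)-4-ethynyl-3,5,5-trimethylcyclohex-3-en-1-yl acetate F7 and leaves alcohol 10. Methanolysis of F7 (K2CO3, MeOH) returns to the route at 9. If the enzyme prefers the other enantiomer, the roles of ester and alcohol are exchanged; either way both halves of the racemate are used.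

**Step 19.** Oxygen delivery needs the hydroxyl axial and syn to an axial methyl, and the alkene is deactivated by the alkyne. A slow directed reaction may therefore be overtaken by undirected epoxidation, with loss of facial selectivity. In the acid step, opening at the propargylic C6′ or rearrangement of the tertiary propargylic alcohol may compete.

**Step 16.** The phosphonate carbanion is an allyl–propargyl anion, so the C15=C16 geometry may erode before the addition, and the new C13=C14 bond may form as an E/Z mixture. Neither can be repaired by equilibration, since the enyne double bonds have no clear E preference.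
Fallback: a stereoretentive cross-coupling.
- Set out from 13 and convert it by Takai olefination (CrCl2, CHI3) into (1R)-4-[(3E,5E)-6-iodo-3-methylhexa-3,5-dien-1-yn-1-yl]-3,5,5-trimethylcyclohex-3-en-1-ol F8.
- Oxidise 17 with MnO2 to (2E)-3-methyl-5-(trimethylsilyl)pent-2-en-4-ynal F9.
- Homologate F9 with CrCl2, LiI and Cl2CHB(pin) to trimethyl[(3E,5E)-3-methyl-6-(4,4,5,5-tetramethyl-1,3,2-dioxaborolan-2-yl)hexa-3,5-dien-1-yn-1-yl]silane F10.
- Suzuki coupling of F8 with F10 (Pd(PPh3)4, aq. K3PO4, THF) forms C12–C13 with retention and returns to the route at 20, which is desilylated to 21 as before.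

**Step 18.** Oxidative addition may occur at the α-C–Br bond or at both, the acid may close 6-endo to a 2-pyranone, and the alkyne may homocouple. All of these would consume the most advanced ring A intermediate.
Fallback: separate coupling from ring closure.
- Set out from 23 and esterify it (MeOH, H2SO4) to methyl (2E)-2,3-dibromoprop-2-enoate F11, for which β-selective coupling of the ester is the better-established case.
- Couple F11 with 21 (PdCl2(PPh3)2, CuI, Et3N) to methyl (2E,6E,8E,10E,12E)-2-bromo-15-[(4R)-4-hydroxy-2,6,6-trimethylcyclohex-1-en-1-yl]-6,13-dimethylpentadeca-2,6,8,10,12-pentaene-4,14-diynoate F12.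
- Saponify F12 (LiOH, aq. THF) to the acid 24, now isolated.
- Close the ring with AgNO3 (cat.) in acetone, which favours the 5-exo mode, and return to the route at 25.

## Further compounds

F1 | step 2 | ethyl 2,6,6-trimethyl-4-oxocyclohex-2-ene-1-carboxylate | CCOC(=O)C1C(C)=CC(=O)CC1(C)C
F2 | step 2 | ethyl 4-[(tert-butyldimethylsilyl)oxy]-2,6,6-trimethylcyclohexa-1,3-diene-1-carboxylate | CCOC(=O)C1=C(C)C=C(O[Si](C)(C)C(C)(C)C)CC1(C)C
F3 | step 2 | {4-[(tert-butyldimethylsilyl)oxy]-2,6,6-trimethylcyclohexa-1,3-dien-1-yl}methanol | CC1=C(CO)C(C)(C)CC(O[Si](C)(C)C(C)(C)C)=C1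
F4 | step 2 | 4-[(tert-butyldimethylsilyl)oxy]-2,6,6-trimethylcyclohexa-1,3-diene-1-carbaldehyde | CC1=C(C=O)C(C)(C)CC(O[Si](C)(C)C(C)(C)C)=C1
F5 | step 2 | tert-butyl[(4-ethynyl-3,5,5-trimethylcyclohexa-1,3-dien-1-yl)oxy]dimethylsilane | CC1=C(C#C)C(C)(C)CC(O[Si](C)(C)C(C)(C)C)=C1
F6 | step 7 | rac-4-ethynyl-3,5,5-trimethylcyclohex-3-en-1-ol | CC1=C(C#C)C(C)(C)CC(O)C1
F7 | step 7 | (1R)-4-ethynyl-3,5,5-trimethylcyclohex-3-en-1-yl acetate | CC1=C(C#C)C(C)(C)C[C@H](OC(C)=O)C1
F8 | step 16 | (1R)-4-[(3E,5E)-6-iodo-3-methylhexa-3,5-dien-1-yn-1-yl]-3,5,5-trimethylcyclohex-3-en-1-ol | CC1=C(C#C/C(C)=C/C=C/I)C(C)(C)C[C@H](O)C1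
F9 | step 16 | (2E)-3-methyl-5-(trimethylsilyl)pent-2-en-4-ynal | C[Si](C)(C)C#C/C(C)=C/C=O
F10 | step 16 | trimethyl[(3E,5E)-3-methyl-6-(4,4,5,5-tetramethyl-1,3,2-dioxaborolan-2-yl)hexa-3,5-dien-1-yn-1-yl]silane | CC1(C)OB(/C=C/C=C(C)/C#C[Si](C)(C)C)OC1(C)C
F11 | step 18 | methyl (2E)-2,3-dibromoprop-2-enoate | COC(=O)/C(Br)=C\Br
F12 | step 18 | methyl (2E,6E,8E,10E,12E)-2-bromo-15-[(4R)-4-hydroxy-2,6,6-trimethylcyclohex-1-en-1-yl]-6,13-dimethylpentadeca-2,6,8,10,12-pentaene-4,14-diynoate | CC1=C(C#C/C(C)=C/C=C/C=C/C=C(C)/C#C/C=C(/Br)C(=O)OC)C(C)(C)C[C@H](O)C1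
A1 | alternative 1 | (1R,2S,4R)-1-ethynyl-2,6,6-trimethylcyclohexane-1,2,4-triol (ring B ethynyl triol) | C#C[C@]1(O)C(C)(C)C[C@@H](O)C[C@]1(C)O
A2 | alternative 1 | (1S)-4-ethynyl-3,5,5-trimethylcyclohex-3-en-1-ol | CC1=C(C#C)C(C)(C)C[C@@H](O)C1
A3 | alternative 1 | (1R,3R,6R)-6-ethynyl-1,5,5-trimethyl-7-oxabicyclo[4.1.0]heptan-3-ol (syn-epoxide) | C#C[C@]1(O2)C(C)(C)C[C@@H](O)C[C@]12C
A4 | alternative 2 | (5Z)-5-{(2E)-4-[(tert-butyldimethylsilyl)oxy]-2-methylbut-2-en-1-ylidene}-3-{(E)-2-[(1S,2S,4R)-4-[(tert-butyldimethylsilyl)oxy]-1,2-dihydroxy-2,6,6-trimethylcyclohexyl]ethenyl}furan-2(5H)-one | CC(C)(C)[Si](C)(C)OC/C=C(C)/C=C2C=C(/C=C/[C@]3(O)C(C)(C)C[C@@H](O[Si](C)(C)C(C)(C)C)C[C@]3(C)O)C(=O)O/2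
A5 | alternative 2 | (1E,3Z,7E)-9-[(tert-butyldimethylsilyl)oxy]-1-[(1S,2S,4R)-4-[(tert-butyldimethylsilyl)oxy]-1,2-dihydroxy-2,6,6-trimethylcyclohexyl]-3-iodo-7-methylnona-1,3,7-trien-5-one | CC(C)(C)[Si](C)(C)OC/C=C(C)/CC(=O)/C=C(I)/C=C/[C@]1(O)C(C)(C)C[C@@H](O[Si](C)(C)C(C)(C)C)C[C@]1(C)O
A6 | alternative 3 | 1-ethynyl-6,8,8-trimethyl-2,3-dioxabicyclo[2.2.2]oct-5-ene (racemic, drawn as the enantiomer that maps onto ring B) | C#C[C@]3(OO4)C(C)(C)C[C@@H]4C=C3C
A7 | alternative 3 | 1-ethynyl-2,6,6-trimethylcyclohexa-1,3-diene | CC1=C(C#C)C(C)(C)CC=C1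
A8 | alternative 3 | safranal (2,6,6-trimethylcyclohexa-1,3-diene-1-carbaldehyde) | CC1=C(C=O)C(C)(C)CC=C1
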